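## Retrosynthetic overview

1. Feature: in ring A the depside carbonyl carbon stands on C1 and the CH2 of the 2-oxopentyl chain on the adjacent C6, while C2 on the other side of C1 bears oxygen. Two vicinal carbon substituents beside an oxygen are the pattern left by C–C insertion of a 3-alkoxyaryne.
2. Depside C(=O)–O bond: ring A acid (2-OBn, ketone masked as a dioxolane) plus the 4-OH of benzyl olivetolate. Ketal hydrolysis and hydrogenolysis come last.
3. Side-chain C(=O)–propyl bond: arylacetyl chloride plus n-propylzinc bromide. The acid comes from the unhindered ester of a homophthalate diester.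
4. Key disconnection: the aryl–CO2Me and aryl–CH2 bonds are made together from 3,5-dimethoxybenzyne and dimethyl malonate. The silylaryl triflate comes from 3,5-dimethoxyphenol by carbamate-directed ortho-silylation.
5. Rings: none is built, because both benzene rings are bought. The four-membered ring of the key step and the dioxolane are transient.

Key step: step 4

Assumption: n-propylzinc bromide (0.5 M in THF) and olivetolic acid are taken as purchasable. The target has no stereocentre, so no stereocontrol is required.

## Route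

Step 1
Reactants: 1 3,5-dimethoxyphenol
Product: 2 3,5-dimethoxyphenyl N-isopropylcarbamate
Conditions: i-PrNCO (1.5 equiv), Et3N (0.2 equiv), CH2Cl2, rt
Reagents that add atoms: isopropyl isocyanate, CC(C)N=C=O
Why: Amine-catalysed addition of the phenol O–H to the isocyanate (carbamoylation) should be clean and installs the strongest ortho-directing group on the ring in a form that mild base removes later.

Step 2
Reactants: 2 3,5-dimethoxyphenyl N-isopropylcarbamate
Product: 6 3,5-dimethoxy-2-(trimethylsilyl)phenyl N-isopropylcarbamate, via N-silyl carbamate 3 (not isolated), via aryllithium 4 (not isolated), via bis-silyl carbamate 5 (not isolated)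
Conditions: TBSOTf (1.1 equiv), TMEDA (1.1 equiv), Et2O, 0 °C → rt; TMEDA (2 equiv), n-BuLi (2.1 equiv), −78 °C; TMSCl (3 equiv), −78 °C → rt; aq NaHSO4 work-up
Reagents that add atoms: chlorotrimethylsilane, C[Si](C)(C)Cl; tert-butyldimethylsilyl trifluoromethanesulfonate, CC(C)(C)[Si](C)(C)OS(=O)(=O)C(F)(F)F (silyl group of 3–5 only); n-butyllithium, [Li]CCCC (lithium of 4 only)
Why: Directed ortho-metalation: N-silylation masks the carbamate N–H, the O-carbamate and the neighbouring methoxy group then jointly steer n-BuLi to the carbon between them (C2 and C6 are equivalent, and C4 lies only between two weaker methoxy directors), TMSCl traps aryllithium 4 at −78 °C before an anionic Fries shift can set in, and the acidic work-up hydrolyses only the N–Si bond of 5.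

Step 3
Reactants: 6 3,5-dimethoxy-2-(trimethylsilyl)phenyl N-isopropylcarbamate
Product: 8 3,5-dimethoxy-2-(trimethylsilyl)phenyl trifluoromethanesulfonate, via silylphenol 7 (not isolated)
Conditions: DBU (1.5 equiv), Et2NH (1.2 equiv), MeCN, 40 °C; then PhNTf2 (1.5 equiv), rt
Reagents that add atoms: N-phenylbis(trifluoromethanesulfonimide), O=S(=O)(N(c1ccccc1)S(=O)(=O)C(F)(F)F)C(F)(F)F
Why: DBU triggers E1cB cleavage of the secondary carbamate, diethylamine scavenges the released isopropyl isocyanate as a urea, and the phenoxide of 7 is O-sulfonylated in the same flask by PhNTf2 (triflation), all under conditions mild enough to keep the aryl–silicon bond.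

Step 4
Reactants: 8 3,5-dimethoxy-2-(trimethylsilyl)phenyl trifluoromethanesulfonate; 9 dimethyl malonate (2 equiv)
Product: 12 methyl 2,4-dimethoxy-6-(2-methoxy-2-oxoethyl)benzoate, via 3,5-dimethoxybenzyne 10 (not isolated), via benzocyclobutenoxide 11 (not isolated)
Conditions: KF (3 equiv), 18-crown-6 (3 equiv), THF, 0 °C → rt, slow addition of 8
Reagents that add atoms: none
Why: Fluoride attacks silicon and triflate leaves (1,2-elimination of the ortho-silylaryl triflate), giving aryne 10 whose triple bond has one methoxy group directly beside it. The malonate enolate adds to the aryne carbon remote from that methoxy group, the aryl anion formed next to the methoxy group closes on one ester carbonyl (4-exo-trig) to alkoxide 11, and fragmentation of the strained four-membered ring breaks the old malonate C–C(=O) bond, so aryl–CO2Me and aryl–CH2CO2Me stand on neighbouring carbons and no ring remains in 12. The closest known reaction type is aryne acyl-alkylation, the insertion of arynes from ortho-silylaryl triflates into the C–C sigma bond of malonates and beta-keto esters, which is established for 3-alkoxyarynes. The selectivity needed is the regiochemistry of the first addition, and the flanking methoxy group secures it by distorting the triple bond so that the remote carbon is the more electrophilic one and by stabilising the adjacent aryl anion inductively, an effect the distant second methoxy group is too weak to overturn. No stereocentre is created, because the two sp3 centres of 11 vanish on ring opening. Excess 9 keeps the far more acidic malonate as the dominant carbanion, which should suppress a second arylation of the product, and the enolate released by fragmentation deprotonates fresh 9, so fluoride is consumed only in the desilylation.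

Step 5
Reactants: 12 methyl 2,4-dimethoxy-6-(2-methoxy-2-oxoethyl)benzoate
Product: 13 methyl 2-hydroxy-4-methoxy-6-(2-methoxy-2-oxoethyl)benzoate
Conditions: BCl3 (1 M in CH2Cl2, 2.2 equiv), CH2Cl2, −78 → 0 °C; H2O quench
Reagents that add atoms: none
Why: Chelation-controlled aryl ether cleavage: BCl3 binds between the benzoate carbonyl oxygen and the ortho methoxy oxygen so that chloride demethylates only that ether while the C4 methoxy group and both methyl esters survive at or below 0 °C, and running the step before the ketone exists excludes Lewis-acid-induced enol lactonisation.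

Step 6
Reactants: 13 methyl 2-hydroxy-4-methoxy-6-(2-methoxy-2-oxoethyl)benzoate
Product: 14 methyl 2-(benzyloxy)-4-methoxy-6-(2-methoxy-2-oxoethyl)benzoate
Conditions: BnBr (1.2 equiv), K2CO3 (2 equiv), DMF, 50 °C
Reagents that add atoms: benzyl bromide, BrCc1ccccc1
Why: Williamson ether synthesis: carbonate deprotonates the phenol but not appreciably the arylacetate CH2, so O-benzylation should be the only alkylation, and benzyl is chosen because it leaves together with the ring B benzyl ester in the last step.

Step 7
Reactants: 14 methyl 2-(benzyloxy)-4-methoxy-6-(2-methoxy-2-oxoethyl)benzoate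
Product: 15 2-[3-(benzyloxy)-5-methoxy-2-(methoxycarbonyl)phenyl]acetic acid
Conditions: LiOH·H2O (1.2 equiv), THF–MeOH–H2O 3:1:1, 0 °C → rt; then 1 M HCl
Reagents that add atoms: lithium hydroxide, [Li+].[OH-]
Why: Chemoselective saponification (BAc2): hydroxide reaches the unhindered arylacetic ester easily, whereas the benzoate carbonyl is shielded by two ortho substituents and should stay intact at room temperature.

Step 8
Reactants: 15 2-[3-(benzyloxy)-5-methoxy-2-(methoxycarbonyl)phenyl]acetic acid; 16 n-propylzinc bromide (0.5 M in THF, 1.3 equiv)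
Product: 18 methyl 2-(benzyloxy)-4-methoxy-6-(2-oxopentyl)benzoate, via acid chloride 17 (not isolated)
Conditions: (COCl)2 (1.3 equiv), cat. DMF, CH2Cl2, 0 °C → rt, evaporate; then 16, Pd(PPh3)4 (3 mol %), THF, 0 °C → rt
Reagents that add atoms: oxalyl chloride, O=C(Cl)C(=O)Cl (chlorine of 17 only)
Why: DMF-catalysed acid chloride formation followed by Negishi-type acylation: zerovalent palladium inserts into the C–Cl bond, the non-basic alkylzinc transfers propyl faster than decarbonylation or beta-hydride loss, and the reagent attacks neither the hindered ester, the product ketone nor the acidic benzylic CH2.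

Step 9
Reactants: 18 methyl 2-(benzyloxy)-4-methoxy-6-(2-oxopentyl)benzoate
Product: 19 methyl 2-(benzyloxy)-4-methoxy-6-[(2-propyl-1,3-dioxolan-2-yl)methyl]benzoate
Conditions: TMSOCH2CH2OTMS (2 equiv), TMSOTf (0.1 equiv), CH2Cl2, −78 → −20 °C; pyridine quench
Reagents that add atoms: 1,2-bis(trimethylsilyloxy)ethane, C[Si](C)(C)OCCO[Si](C)(C)C
Why: Noyori ketalisation: formation of hexamethyldisiloxane drives dioxolane formation irreversibly under aprotic low-temperature catalysis, so the keto ester is never exposed to the hot protic acid that would close it to an isocoumarin.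

Step 10
Reactants: 19 methyl 2-(benzyloxy)-4-methoxy-6-[(2-propyl-1,3-dioxolan-2-yl)methyl]benzoate
Product: 20 2-(benzyloxy)-4-methoxy-6-[(2-propyl-1,3-dioxolan-2-yl)methyl]benzoic acid
Conditions: KOH (10 equiv), DMSO–H2O 4:1, 90 °C; then cold 1 M KHSO4 to pH 4, EtOAc extraction, used at once
Reagents that add atoms: potassium hydroxide, [K+].[OH-]
Why: Forced saponification of a di-ortho-substituted benzoate by poorly solvated hydroxide in aqueous DMSO: dioxolane, benzyl ether and aryl methyl ether are base-stable, the masked ketone cannot form an enol lactone, and a cold, barely acidic work-up with prompt use should spare the ketal from the neighbouring carboxyl group.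

Step 11
Reactants: 21 olivetolic acid (2,4-dihydroxy-6-pentylbenzoic acid)
Product: 22 benzyl 2,4-dihydroxy-6-pentylbenzoate (benzyl olivetolate)
Conditions: BnBr (1.05 equiv), KHCO3 (1.2 equiv), DMF, rt
Reagents that add atoms: benzyl bromide, BrCc1ccccc1
Why: Carboxylate O-alkylation (SN2): hydrogen carbonate ionises only the carboxylic acid, so the phenols should stay free, and room temperature avoids decarboxylation of the resorcylic acid.

Step 12
Reactants: 20 2-(benzyloxy)-4-methoxy-6-[(2-propyl-1,3-dioxolan-2-yl)methyl]benzoic acid; 22 benzyl 2,4-dihydroxy-6-pentylbenzoate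
Product: 23 benzyl 4-({2-(benzyloxy)-4-methoxy-6-[(2-propyl-1,3-dioxolan-2-yl)methyl]benzoyl}oxy)-2-hydroxy-6-pentylbenzoate
Conditions: DCC (1.2 equiv), DMAP (0.3 equiv), CH2Cl2, 0 °C → rt
Reagents that add atoms: none
Why: Steglich esterification: carbodiimide activation with DMAP acyl transfer works under non-acidic conditions that keep the ketal, and only the 4-OH of 22 should react because the 2-OH is tied up in a hydrogen bond to the adjacent benzyl ester carbonyl and is crowded by it.

Step 13
Reactants: 23 benzyl 4-({2-(benzyloxy)-4-methoxy-6-[(2-propyl-1,3-dioxolan-2-yl)methyl]benzoyl}oxy)-2-hydroxy-6-pentylbenzoate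
Product: 24 benzyl 4-{[2-(benzyloxy)-4-methoxy-6-(2-oxopentyl)benzoyl]oxy}-2-hydroxy-6-pentylbenzoate
Conditions: 2 M aq HCl–THF 1:5, rt, monitored; pH 7 buffer quench
Reagents that add atoms: water, O
Why: Acid-catalysed ketal hydrolysis: the dioxolane of a dialkyl-type ketone ionises in dilute aqueous acid far faster than an aryl or benzyl ester is hydrolysed, and a short reaction time with a neutral quench limits enolisation of the freed ketone towards the depside carbonyl.

Step 14
Reactants: 24 benzyl 4-{[2-(benzyloxy)-4-methoxy-6-(2-oxopentyl)benzoyl]oxy}-2-hydroxy-6-pentylbenzoate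
Product: 25 glomelliferic acid
Conditions: H2 (1 atm), Pd/C (10 wt % Pd), EtOAc, rt
Reagents that add atoms: none
Why: Catalytic hydrogenolysis removes the benzyl ether and the benzyl ester together under neutral conditions that should leave the aliphatic ketone, the depside ester and the decarboxylation-prone salicylic acid unit untouched.

## Compound list

1 | 3,5-dimethoxyphenol | COc1cc(O)cc(OC)c1 | starting material
2 | 3,5-dimethoxyphenyl N-isopropylcarbamate | COc1cc(OC)cc(OC(=O)NC(C)C)c1 | intermediate
3 | 3,5-dimethoxyphenyl N-(tert-butyldimethylsilyl)-N-isopropylcarbamate (not isolated) | COc1cc(OC)cc(OC(=O)N(C(C)C)[Si](C)(C)C(C)(C)C)c1 | intermediate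
4 | 2-lithio-3,5-dimethoxyphenyl N-(tert-butyldimethylsilyl)-N-isopropylcarbamate (not isolated) | COc1cc(OC)c([Li])c(OC(=O)N(C(C)C)[Si](C)(C)C(C)(C)C)c1 | intermediate
5 | 3,5-dimethoxy-2-(trimethylsilyl)phenyl N-(tert-butyldimethylsilyl)-N-isopropylcarbamate (not isolated) | COc1cc(OC)c([Si](C)(C)C)c(OC(=O)N(C(C)C)[Si](C)(C)C(C)(C)C)c1 | intermediate
6 | 3,5-dimethoxy-2-(trimethylsilyl)phenyl N-isopropylcarbamate | COc1cc(OC)c([Si](C)(C)C)c(OC(=O)NC(C)C)c1 | intermediate
7 | 3,5-dimethoxy-2-(trimethylsilyl)phenol (present as its DBU salt, not isolated) | COc1cc(O)c([Si](C)(C)C)c(OC)c1 | intermediate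
8 | 3,5-dimethoxy-2-(trimethylsilyl)phenyl trifluoromethanesulfonate | COc1cc(OC)c([Si](C)(C)C)c(OS(=O)(=O)C(F)(F)F)c1 | intermediate
9 | dimethyl malonate | COC(=O)CC(=O)OC | starting material
10 | 3,5-dimethoxybenzyne (not isolated) | COC1=CC(OC)=CC#C1 | intermediate
11 | 3,5,7-trimethoxy-8-(methoxycarbonyl)bicyclo[4.2.0]octa-1,3,5-trien-7-olate (transient alkoxide, stereoisomer mixture, both sp3 centres lost on ring opening, not isolated) | COC(=O)C1c2cc(OC)cc(OC)c2C1([O-])OC | intermediate
12 | methyl 2,4-dimethoxy-6-(2-methoxy-2-oxoethyl)benzoate | COC(=O)Cc1cc(OC)cc(OC)c1C(=O)OC | intermediate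
13 | methyl 2-hydroxy-4-methoxy-6-(2-methoxy-2-oxoethyl)benzoate | COC(=O)Cc1cc(OC)cc(O)c1C(=O)OC | intermediate
14 | methyl 2-(benzyloxy)-4-methoxy-6-(2-methoxy-2-oxoethyl)benzoate | COC(=O)Cc1cc(OC)cc(OCc2ccccc2)c1C(=O)OC | intermediate
15 | 2-[3-(benzyloxy)-5-methoxy-2-(methoxycarbonyl)phenyl]acetic acid | OC(=O)Cc1cc(OC)cc(OCc2ccccc2)c1C(=O)OC | intermediate
16 | n-propylzinc bromide | CCC[Zn]Br | starting material
17 | methyl 2-(benzyloxy)-6-(2-chloro-2-oxoethyl)-4-methoxybenzoate (not isolated) | ClC(=O)Cc1cc(OC)cc(OCc2ccccc2)c1C(=O)OC | intermediate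
18 | methyl 2-(benzyloxy)-4-methoxy-6-(2-oxopentyl)benzoate | CCCC(=O)Cc1cc(OC)cc(OCc2ccccc2)c1C(=O)OC | intermediate
19 | methyl 2-(benzyloxy)-4-methoxy-6-[(2-propyl-1,3-dioxolan-2-yl)methyl]benzoate | CCCC1(Cc2cc(OC)cc(OCc3ccccc3)c2C(=O)OC)OCCO1 | intermediate
20 | 2-(benzyloxy)-4-methoxy-6-[(2-propyl-1,3-dioxolan-2-yl)methyl]benzoic acid | CCCC1(Cc2cc(OC)cc(OCc3ccccc3)c2C(=O)O)OCCO1 | intermediate
21 | olivetolic acid (2,4-dihydroxy-6-pentylbenzoic acid) | CCCCCc1cc(O)cc(O)c1C(=O)O | starting material
22 | benzyl 2,4-dihydroxy-6-pentylbenzoate | CCCCCc1cc(O)cc(O)c1C(=O)OCc1ccccc1 | intermediate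
23 | benzyl 4-({2-(benzyloxy)-4-methoxy-6-[(2-propyl-1,3-dioxolan-2-yl)methyl]benzoyl}oxy)-2-hydroxy-6-pentylbenzoate | CCCCCc1cc(OC(=O)c2c(OCc3ccccc3)cc(OC)cc2CC2(CCC)OCCO2)cc(O)c1C(=O)OCc1ccccc1 | intermediate
24 | benzyl 4-{[2-(benzyloxy)-4-methoxy-6-(2-oxopentyl)benzoyl]oxy}-2-hydroxy-6-pentylbenzoate | CCCCCc1cc(OC(=O)c2c(OCc3ccccc3)cc(OC)cc2CC(=O)CCC)cc(O)c1C(=O)OCc1ccccc1 | intermediate
25 | glomelliferic acid, 2-hydroxy-4-{[2-hydroxy-4-methoxy-6-(2-oxopentyl)benzoyl]oxy}-6-pentylbenzoic acid (achiral) | CCCCCc1cc(OC(=O)c2c(O)cc(OC)cc2CC(=O)CCC)cc(O)c1C(=O)O | target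

## Step count and risks

Total step count: 14.
Longest linear sequence: 13 (steps 1–10 and 12–14). Step 11 is the one-step side branch.

**Step 4 (key step).**
- Risk: the aryl anion may be protonated before it closes on the ester carbonyl (plain alpha-arylation). The carbanion of the product may be arylated a second time. The aryne may also be lost to unproductive trapping.
- Fallback, setting out from 9 and returning at 12: the two C–C bonds are made one after the other by classical chemistry.
- Dimethyl malonate 9 is alpha-arylated with commercial 1-bromo-3,5-dimethoxybenzene (COc1cc(Br)cc(OC)c1; Pd(OAc)2, P(t-Bu)3·HBF4, K3PO4, toluene, 80 °C) to dimethyl 2-(3,5-dimethoxyphenyl)malonate F1.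
- Krapcho demethoxycarbonylation (LiCl, wet DMSO, 150 °C) gives methyl 2-(3,5-dimethoxyphenyl)acetate F2.
- Vilsmeier–Haack formylation (POCl3, DMF) enters ortho to the side chain and para to a methoxy group, giving methyl 2-(2-formyl-3,5-dimethoxyphenyl)acetate F3.
- Pinnick oxidation (NaClO2, NaH2PO4, 2-methyl-2-butene) gives 2,4-dimethoxy-6-(2-methoxy-2-oxoethyl)benzoic acid F4.
- Methylation with MeI and K2CO3 in DMF rejoins the route at 12.

**Step 12 (depside coupling).**
- Risk: acyl transfer at the di-ortho-substituted activated carboxyl may be slow. An O-to-N acyl shift of the carbodiimide adduct, or participation of a neighbouring ketal oxygen, could then take over.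
- Fallback, setting out from 20 and returning at 23: in-situ activation is replaced by an isolable acyl halide of minimal size.
- Acid 20 is treated with cyanuric fluoride and pyridine (CH2Cl2, −10 °C → rt) to give 2-(benzyloxy)-4-methoxy-6-[(2-propyl-1,3-dioxolan-2-yl)methyl]benzoyl fluoride F5.
- F5 is purified and then combined with 22 and Cs2CO3 (1 equiv) in MeCN at rt. The more acidic, non-chelated 4-OH should be acylated to give 23.

**Step 13 (ketal hydrolysis).**
- Risk: once the ketone is freed under acid, its enol may attack the activated aryl ester, which is enol lactonisation with expulsion of ring B. Alternatively the hydrolysis may stall under conditions mild enough to spare the depside bond.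
- Fallback, setting out from 18 and returning at 25: the ketone is masked by a ketal that falls in the final hydrogenolysis, so no acid step follows the coupling.
- Commercial 1,2-benzenedimethanol is silylated (TMSCl, Et3N, CH2Cl2) to 1,2-bis[(trimethylsilyloxy)methyl]benzene F6.
- Ketone 18 reacts with F6 and catalytic TMSOTf (CH2Cl2, −78 → −20 °C) to give the o-xylylene ketal methyl 2-(benzyloxy)-4-methoxy-6-[(3-propyl-1,5-dihydro-2,4-benzodioxepin-3-yl)methyl]benzoate F7.
- KOH in aqueous DMSO at 90 °C gives 2-(benzyloxy)-4-methoxy-6-[(3-propyl-1,5-dihydro-2,4-benzodioxepin-3-yl)methyl]benzoic acid F8.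
- Steglich coupling with 22 gives benzyl 4-({2-(benzyloxy)-4-methoxy-6-[(3-propyl-1,5-dihydro-2,4-benzodioxepin-3-yl)methyl]benzoyl}oxy)-2-hydroxy-6-pentylbenzoate F9.
- H2 over Pd/C in EtOAc then cleaves the benzyl ether, the benzyl ester and both benzylic C–O bonds of the ketal. The resulting hydrate collapses to the ketone, which gives 25 directly.

## Further compounds

F1 | step 4 | dimethyl 2-(3,5-dimethoxyphenyl)malonate | COC(=O)C(C(=O)OC)c1cc(OC)cc(OC)c1
F2 | step 4 | methyl 2-(3,5-dimethoxyphenyl)acetate | COC(=O)Cc1cc(OC)cc(OC)c1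
F3 | step 4 | methyl 2-(2-formyl-3,5-dimethoxyphenyl)acetate | COC(=O)Cc1cc(OC)cc(OC)c1C=O
F4 | step 4 | 2,4-dimethoxy-6-(2-methoxy-2-oxoethyl)benzoic acid | COC(=O)Cc1cc(OC)cc(OC)c1C(=O)O
F5 | step 12 | 2-(benzyloxy)-4-methoxy-6-[(2-propyl-1,3-dioxolan-2-yl)methyl]benzoyl fluoride | CCCC1(Cc2cc(OC)cc(OCc3ccccc3)c2C(=O)F)OCCO1
F6 | step 13 | 1,2-bis[(trimethylsilyloxy)methyl]benzene | C[Si](C)(C)OCc1ccccc1CO[Si](C)(C)C
F7 | step 13 | methyl 2-(benzyloxy)-4-methoxy-6-[(3-propyl-1,5-dihydro-2,4-benzodioxepin-3-yl)methyl]benzoate | CCCC1(Cc2cc(OC)cc(OCc3ccccc3)c2C(=O)OC)OCc2ccccc2CO1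
F8 | step 13 | 2-(benzyloxy)-4-methoxy-6-[(3-propyl-1,5-dihydro-2,4-benzodioxepin-3-yl)methyl]benzoic acid | CCCC1(Cc2cc(OC)cc(OCc3ccccc3)c2C(=O)O)OCc2ccccc2CO1
F9 | step 13 | benzyl 4-({2-(benzyloxy)-4-methoxy-6-[(3-propyl-1,5-dihydro-2,4-benzodioxepin-3-yl)methyl]benzoyl}oxy)-2-hydroxy-6-pentylbenzoate | CCCCCc1cc(OC(=O)c2c(OCc3ccccc3)cc(OC)cc2CC2(CCC)OCc3ccccc3CO2)cc(O)c1C(=O)OCc1ccccc1
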